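**Plan**

The target is an achiral 20-membered bis(bibenzyl), C28H24O4. Its rings are A (3-OH, 4-OAr), B (meta-phenylene), C (para-phenylene) and D (3-OAr, 4-OH). It has no stereocentre, so no stereocontrol is needed.
Enabling feature: in both diaryl ethers the ring carbon on oxygen (C-4 of ring C, C-4 of ring A) stands para to a benzylic bridge carbon. A carbonyl at that carbon makes the ring a vinylogous acyl fluoride, so both ethers come from metal-free SNAr without a foreign activating group.
Retrosynthetic cuts: (1) two O–CH3 bonds; (2) CH2 next to ring C back to C=O; (3) O-3(ring D)–C-4(ring C), the macrocyclic cut; (4) ring B–CH2 (ketone α-arylation); (5) the C=C of the A–D bridge (Wittig); (6) O–C-4(ring A) (SNAr).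
Forward order: the A–O–B ether is made first, then ring D is joined, then ring C is joined through 4'-fluoroacetophenone. Its carbonyl first supplies the enolate that builds the B–C bridge and then activates C–F for ring closure.
One hydrogenation saturates the A–D bridge and frees O-3 of ring D. The helper carbonyl is erased by ionic hydrogenation and the methyl ethers by BBr3.

Key step: step 6

Assumption: the macrocycle is conformationally mobile, with no isolable atropisomers, so the SMILES without stereodescriptors defines the target fully.

**Step 1**
Reactants: 1 4-fluoro-3-methoxybenzaldehyde; 2 3-bromophenol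
Product: 3 4-(3-bromophenoxy)-3-methoxybenzaldehyde
Conditions: K2CO3, DMF, 110 °C
Reagents that add atoms: none
Why: SNAr, in which the para-formyl group activates the C–F bond of 1 toward the phenoxide of 2, while the aryl bromide is inert without a metal catalyst.

**Step 2**
Reactants: 4 3-(benzyloxy)-4-methoxybenzyl alcohol
Product: 5 [3-(benzyloxy)-4-methoxybenzyl]triphenylphosphonium bromide
Conditions: PPh3·HBr, MeCN, reflux
Reagents that add atoms: triphenylphosphine hydrobromide, [Br-].[PH+](c1ccccc1)(c1ccccc1)c1ccccc1
Why: Phosphonium salt formation by acid-promoted substitution of an electron-rich benzylic alcohol with PPh3; the aryl benzyl ether should tolerate this weak acid.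

**Step 3**
Reactants: 5 [3-(benzyloxy)-4-methoxybenzyl]triphenylphosphonium bromide; 3 4-(3-bromophenoxy)-3-methoxybenzaldehyde
Product: 7 1-[3-(benzyloxy)-4-methoxyphenyl]-2-[4-(3-bromophenoxy)-3-methoxyphenyl]ethene (E/Z mixture), via benzylidene phosphorane 6 (not isolated)
Conditions: KOtBu, THF, 0 °C to rt
Reagents that add atoms: none
Why: Wittig olefination with a semistabilised benzylic ylide; the alkene geometry does not matter because the double bond is saturated in step 5.

**Step 4**
Reactants: 7 bromo stilbene (E/Z mixture); 8 4'-fluoroacetophenone (excess)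
Product: 9 1-(4-fluorophenyl)-2-[3-(4-{2-[3-(benzyloxy)-4-methoxyphenyl]ethenyl}-2-methoxyphenoxy)phenyl]ethanone (E/Z mixture)
Conditions: Pd2(dba)3 (cat.), Xantphos, K3PO4, toluene, 100 °C
Reagents that add atoms: none
Why: Palladium-catalysed ketone α-arylation (Buchwald–Hartwig type): oxidative addition of the C–Br bond to zerovalent palladium, exchange with the potassium enolate of 8, then reductive elimination; the wide-bite-angle ligand and the excess of methyl ketone favour monoarylation, and C–F, stilbene and benzyl ether are untouched.

**Step 5**
Reactants: 9 stilbene fluoro ketone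
Product: 10 1-(4-fluorophenyl)-2-[3-(4-{2-[3-hydroxy-4-methoxyphenyl]ethyl}-2-methoxyphenoxy)phenyl]ethanone (seco phenol)
Conditions: H2 (1 atm), Pd/C (10 wt%), EtOAc, rt, stopped after two equivalents of H2
Reagents that add atoms: none
Why: Heterogeneous catalytic hydrogenation, in which alkene saturation and O-benzyl hydrogenolysis are faster than reduction of an aryl ketone in a neutral, non-protic medium, and the C–F bond is inert.

**Step 6**
Reactants: 10 seco phenol fluoro ketone
Product: 12 20-membered macrocyclic ketone (dimethyl ether of the target with C=O at the bridge carbon bound to ring C), via potassium phenoxide 11 (not isolated)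
Conditions: KHMDS (1.0 equiv), THF, 0 °C; then syringe-pump addition (24 h) into DMSO, 18-crown-6, 130 °C, Ar, final 2 mM
Reagents that add atoms: none
Why: Addition–elimination (SNAr): the O-3 phenoxide of ring D adds to C-4 of ring C, the para bridge carbonyl takes up the charge of the Meisenheimer adduct as an oxyanion, and loss of fluoride gives the diaryl ether. The closest known reaction type is the displacement of fluoride from 4-fluorophenyl ketones by phenoxides, as used for aryl ether ketones and their macrocyclic oligomers under pseudo-high dilution. The closure is an end-to-end 20-membered macrocyclisation (shortest path through two para- and two meta-phenylenes) by attack of oxygen on a trigonal ring carbon with the leaving C–F bond outside the new ring, and it creates no stereocentre. Only one free OH is present (O-4 of ring D and O-3 of ring A are methyl ethers) and only one activated C–F bond, so O-3/C-4 is the sole possible pairing, and slow addition to a low stationary concentration favours ring over oligomer. The α-CH2 of the ketone is about as acidic as the phenol and its enolate would switch the activation off, so exactly one equivalent of base is consumed before heating; the monoanion then equilibrates between the unreactive enolate and the reactive phenoxide and drains through the latter. Oxygen is excluded to protect that enolate.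

**Step 7**
Reactants: 12 macrocyclic ketone
Product: 13 macrocyclic dimethyl ether (O,O'-dimethyl derivative of the target)
Conditions: Et3SiH (excess), TFA, CH2Cl2, 0 °C to rt
Reagents that add atoms: none
Why: Ionic hydrogenation, in which the para-aryloxy group of ring C stabilises the benzylic cation formed by protonation and loss of water, and two hydride transfers from silicon turn C=O into CH2 without touching aryl or methyl ethers.

**Step 8**
Reactants: 13 macrocyclic dimethyl ether
Product: 14 target bis(bibenzyl)
Conditions: BBr3, CH2Cl2, −78 °C to rt; then H2O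
Reagents that add atoms: none
Why: Lewis-acid cleavage of aryl methyl ethers by attack of bromide on the O-methyl carbon of the boron-complexed ether; the diaryl ethers have no sp3 carbon on oxygen and survive.

**Compound list**

1 | 4-fluoro-3-methoxybenzaldehyde | COc1cc(C=O)ccc1F | starting material
2 | 3-bromophenol | Oc1cccc(Br)c1 | starting material
3 | 4-(3-bromophenoxy)-3-methoxybenzaldehyde | COc1cc(C=O)ccc1Oc1cccc(Br)c1 | intermediate
4 | 3-(benzyloxy)-4-methoxybenzyl alcohol | COc1ccc(CO)cc1OCc1ccccc1 | starting material
5 | [3-(benzyloxy)-4-methoxybenzyl]triphenylphosphonium bromide | COc1ccc(C[P+](c2ccccc2)(c2ccccc2)c2ccccc2)cc1OCc1ccccc1.[Br-] | intermediate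
6 | [3-(benzyloxy)-4-methoxybenzylidene]triphenylphosphorane (not isolated) | COc1ccc(C=P(c2ccccc2)(c2ccccc2)c2ccccc2)cc1OCc1ccccc1 | intermediate
7 | bromo stilbene, E/Z mixture (geometry left open) | COc1ccc(C=Cc2ccc(Oc3cccc(Br)c3)c(OC)c2)cc1OCc1ccccc1 | intermediate
8 | 4'-fluoroacetophenone | CC(=O)c1ccc(F)cc1 | starting material
9 | stilbene fluoro ketone, E/Z mixture (geometry left open) | COc1ccc(C=Cc2ccc(Oc3cccc(CC(=O)c4ccc(F)cc4)c3)c(OC)c2)cc1OCc1ccccc1 | intermediate
10 | seco phenol fluoro ketone | COc1ccc(CCc2ccc(Oc3cccc(CC(=O)c4ccc(F)cc4)c3)c(OC)c2)cc1O | intermediate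
11 | potassium phenoxide of 10 (not isolated) | COc1ccc(CCc2ccc(Oc3cccc(CC(=O)c4ccc(F)cc4)c3)c(OC)c2)cc1[O-].[K+] | intermediate
12 | macrocyclic ketone | COc1cc2ccc1Oc1cccc(c1)CC(=O)c1ccc(cc1)Oc1cc(ccc1OC)CC2 | intermediate
13 | macrocyclic dimethyl ether | COc1cc2ccc1Oc1cccc(c1)CCc1ccc(cc1)Oc1cc(ccc1OC)CC2 | intermediate
14 | target bis(bibenzyl) | Oc1cc2ccc1Oc1cccc(c1)CCc1ccc(cc1)Oc1cc(ccc1O)CC2 | target

**Step count**

Total steps: 8. The longest linear sequence is 7 steps (steps 1, 3, 4, 5, 6, 7, 8).

**Steps most likely to fail**

**Step 6.** Enolisation of the bridge ketone may switch off the activation. Ring closure could then become slower than intermolecular displacement and slow base-induced degradation at 130 °C.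

- The fallback replaces SNAr by an oxidative copper coupling and needs no carbonyl helper. It sets out from 7 and returns at 13.
- A Heck reaction of 7 with commercial 4-vinylphenylboronic acid MIDA ester (Pd(OAc)2, P(o-tol)3, Et3N, DMF, 90 °C) should give the bis-stilbene MIDA boronate F1.
- H2 over Pd/C saturates both alkenes and removes the benzyl group, giving the phenol MIDA boronate F2.
- Aqueous NaOH in THF frees the seco boronic acid F3.
- A Chan–Lam macrocyclisation (Cu(OAc)2, pyridine, Et3N, 4 Å sieves, CH2Cl2, air, rt, high dilution) forms the same O-3(ring D)–C-4(ring C) bond and delivers 13 directly.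

**Step 4.** The more acidic product enolate may be arylated a second time, or the catalyst may be lost to insertion into the stilbene.

- The fallback builds the ketone by acyl substitution instead of cross-coupling. It sets out from 1 (with 5) and returns at 9.
- Commercial 3-hydroxyphenylacetic acid is coupled with N,O-dimethylhydroxylamine hydrochloride (EDC, Et3N, CH2Cl2) to give the phenolic Weinreb amide F4.
- SNAr of F4 on 1 (K2CO3, DMF, 110 °C) gives the aldehyde Weinreb amide F5.
- Wittig reaction of F5 with 5 (KOtBu, THF) gives the stilbene Weinreb amide F6.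
- Addition of 4-fluorophenylmagnesium bromide to F6 (THF, 0 °C) gives 9.

**Step 5.** The ketone may be reduced to the carbinol or to methylene before the benzyl ether is fully cleaved. That would remove the activation needed in step 6.

- The fallback uses two non-catalytic operations in place of hydrogenation. It sets out from 9 and returns at 10.
- Diimide reduction (dipotassium azodicarboxylate, AcOH, MeOH/THF, rt) saturates only the alkene and gives the saturated benzyl ether ketone F7.
- BCl3 with pentamethylbenzene (CH2Cl2, −78 °C) then removes the benzyl group selectively and gives 10.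

**Further compounds**

F1 | step 6 | bis-stilbene MIDA boronate (E/Z mixture) | CN1CC(=O)OB(OC(=O)C1)c1ccc(C=Cc2cccc(Oc3ccc(C=Cc4ccc(OC)c(OCc5ccccc5)c4)cc3OC)c2)cc1
F2 | step 6 | phenol MIDA boronate | CN1CC(=O)OB(OC(=O)C1)c1ccc(CCc2cccc(Oc3ccc(CCc4ccc(OC)c(O)c4)cc3OC)c2)cc1
F3 | step 6 | seco boronic acid | OB(O)c1ccc(CCc2cccc(Oc3ccc(CCc4ccc(OC)c(O)c4)cc3OC)c2)cc1
F4 | step 4 | 2-(3-hydroxyphenyl)-N-methoxy-N-methylacetamide | CON(C)C(=O)Cc1cccc(O)c1
F5 | step 4 | 2-[3-(4-formyl-2-methoxyphenoxy)phenyl]-N-methoxy-N-methylacetamide | CON(C)C(=O)Cc1cccc(Oc2ccc(C=O)cc2OC)c1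
F6 | step 4 | stilbene Weinreb amide (E/Z mixture) | CON(C)C(=O)Cc1cccc(Oc2ccc(C=Cc3ccc(OC)c(OCc4ccccc4)c3)cc2OC)c1
F7 | step 5 | saturated benzyl ether fluoro ketone | COc1ccc(CCc2ccc(Oc3cccc(CC(=O)c4ccc(F)cc4)c3)c(OC)c2)cc1OCc1ccccc1
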